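**Retrosynthetic overview**
1. Target 25 ⇐ 23 (desilylation, acetylation) ⇐ 20 by a three-carbon extension of the side chain (glycol cleavage, Wittig, MeMgBr).
2. The nine-membered ring of 20, the only ring, ⇐ seco ester 18 by intramolecular B-alkyl Suzuki–Miyaura coupling; it is formed after the sigmatropic step.
3. 18 ⇐ allylic dienoate 14 by a deconjugative Ireland–Claisen [3,3] rearrangement that forms the C1–C2 ring bond, both stereocentres, the exocyclic methylidene and the side-chain trisubstituted alkene.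
4. 14 ⇐ acid 8 (from pent-3-yn-1-ol) + carbinol 12 (enyne 10 + (S)-glyceraldehyde acetonide 11, the sole source of chirality).

Assumption: the target is read from the SMILES as (1R,2S,5E) with a (2Z,4E) side chain; 9 and 11 are taken as purchasable.

**Route**

Step 1
Reactants: 1 pent-3-yn-1-ol
Product: 3 (E)-4-iodopent-3-en-1-ol, via alkenylzirconocene 2 (not isolated)
Conditions: Cp2Zr(H)Cl (2.3 equiv), THF, rt then 40 °C; I2, 0 °C; aq. Na2S2O3
Reagents that add atoms: iodine (II)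
Why: Hydrozirconation is a syn addition and, once the first equivalent has capped the hydroxyl as a zirconium alkoxide, excess reagent equilibrates Zr to the less hindered methyl-bearing alkyne carbon, so iodinolysis with retention gives the (E)-2-iodoalkene (no stereocentre formed).

Step 2
Reactants: 3 (E)-4-iodopent-3-en-1-ol
Product: 4 (E)-4-iodopent-3-en-1-yl 4-methylbenzenesulfonate
Conditions: TsCl, Et3N, cat. DMAP, CH2Cl2, 0 °C → rt
Reagents that add atoms: 4-methylbenzenesulfonyl chloride (Cc1ccc(cc1)S(Cl)(=O)=O)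
Why: Standard O-sulfonylation turns the primary alcohol into a leaving group without touching the vinyl iodide geometry.

Step 3
Reactants: 4 (E)-4-iodopent-3-en-1-yl 4-methylbenzenesulfonate
Product: 5 (E)-6-iodohept-5-en-1-yne
Conditions: LiC≡CH·H2NCH2CH2NH2 (1.5 equiv), DMSO, 15 °C → rt
Reagents that add atoms: lithium acetylide ethylenediamine complex ([Li+].[C-]#C.NCCN)
Why: SN2 alkylation of acetylide by the primary tosylate in a dipolar aprotic solvent installs the terminal alkyne, the vinyl iodide being inert to SN2.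

Step 4
Reactants: 5 (E)-6-iodohept-5-en-1-yne
Product: 7 methyl (2E,6E)-7-iodo-3-methylocta-2,6-dienoate, via alkenylalane 6 (not isolated)
Conditions: AlMe3 (2.5 equiv), Cp2ZrCl2 (0.25 equiv), CH2Cl2, 0 °C → rt; then ClCO2Me, 0 °C → rt
Reagents that add atoms: trimethylaluminium (C[Al](C)C); methyl chloroformate (COC(Cl)=O)
Why: Negishi zirconium-catalysed carboalumination adds Me and Al syn across the terminal alkyne (Me to the internal carbon) and the alkenylalane is acylated with retention, giving the 2E enoate whose 3-methyl is cis to the ester.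

Step 5
Reactants: 7 methyl (2E,6E)-7-iodo-3-methylocta-2,6-dienoate
Product: 8 (2E,6E)-7-iodo-3-methylocta-2,6-dienoic acid
Conditions: LiOH·H2O, THF/MeOH/H2O, 40 °C; then 1 M HCl
Reagents that add atoms: lithium hydroxide ([Li+].[OH-])
Why: Ester saponification, which leaves both alkene geometries and the vinyl iodide untouched.

Step 6
Reactants: 9 tert-butyl(diphenyl)(prop-2-yn-1-yloxy)silane
Product: 10 tert-butyl(pent-4-en-2-yn-1-yloxy)diphenylsilane
Conditions: vinyl bromide (1 M in THF, 2 equiv), Pd(PPh3)2Cl2 (2 mol%), CuI (4 mol%), Et3N, THF, rt, sealed vessel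
Reagents that add atoms: vinyl bromide (C=CBr)
Why: Sonogashira sp–sp2 coupling gives the conjugated 1,3-enyne needed to direct the next step.

Step 7
Reactants: 10 tert-butyl(pent-4-en-2-yn-1-yloxy)diphenylsilane; 11 (S)-2,2-dimethyl-1,3-dioxolane-4-carbaldehyde
Product: 12 (1R,2E)-2-{[tert-butyl(diphenyl)silyl]oxymethyl}-1-[(4S)-2,2-dimethyl-1,3-dioxolan-4-yl]penta-2,4-dien-1-ol
Conditions: Ni(cod)2 (10 mol%), P(c-C5H9)3 (20 mol%), Et3B (2.5 equiv), EtOAc, rt; aq. NaHCO3; chromatography to remove the minor syn isomer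
Reagents that add atoms: none
Why: In this nickel-catalysed reductive alkyne–aldehyde coupling the conjugated alkene steers C–C bond formation to the distal alkyne carbon, H and the carbinol carbon add cis (vinyl trans to the carbinol carbon), and Felkin–Anh attack anti to the α-oxygen of 11 sets the new carbinol as R (1,2-anti), so it is controlled by the purchased stereocentre.

Step 8
Reactants: 8 (2E,6E)-7-iodo-3-methylocta-2,6-dienoic acid; 12 (1R,2E)-2-{[tert-butyl(diphenyl)silyl]oxymethyl}-1-[(4S)-2,2-dimethyl-1,3-dioxolan-4-yl]penta-2,4-dien-1-ol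
Product: 14 (1R,2E)-2-{[tert-butyl(diphenyl)silyl]oxymethyl}-1-[(4S)-2,2-dimethyl-1,3-dioxolan-4-yl]penta-2,4-dien-1-yl (2E,6E)-7-iodo-3-methylocta-2,6-dienoate, via acid chloride 13 (not isolated)
Conditions: 8, (COCl)2, cat. DMF, CH2Cl2, 0 °C → rt, evaporate; then 12, pyridine, CH2Cl2, 0 °C → rt
Reagents that add atoms: none
Why: Acylation through the acid chloride with only pyridine as base avoids γ-deprotonation (E/Z scrambling or deconjugation) of the enoyl unit and leaves the carbinol configuration untouched.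

Step 9
Reactants: 14 (1R,2E)-2-{[tert-butyl(diphenyl)silyl]oxymethyl}-1-[(4S)-2,2-dimethyl-1,3-dioxolan-4-yl]penta-2,4-dien-1-yl (2E,6E)-7-iodo-3-methylocta-2,6-dienoate
Product: 18 methyl (2R,3S,4Z)-4-{[tert-butyl(diphenyl)silyl]oxymethyl}-5-[(4R)-2,2-dimethyl-1,3-dioxolan-4-yl]-3-ethenyl-2-[(5E)-6-iodohepta-1,5-dien-2-yl]pent-4-enoate, via silyl ketene acetal 15 (not isolated), via trimethylsilyl ester 16 (not isolated), via carboxylic acid 17 (not isolated)
Conditions: LiN(iPr)2 (1.3 equiv), THF, −78 °C; Me3SiCl/Et3N, −78 °C → rt, then 55 °C, 3 h; 1 M HCl work-up; then Me3SiCHN2, MeOH/PhMe, 0 °C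
Reagents that add atoms: (trimethylsilyl)diazomethane (C[Si](C)(C)C=[N+]=[N-])
Why: Syn-γ-deprotonation of the methyl cis to the ester gives the (1Z)-dienolate (Me3SiO cis to C3), whose Ireland–Claisen [3,3] rearrangement through a chair with the dioxolanyl group equatorial forms the C2–C3 bond suprafacially, transferring the R carbinol configuration to the 2R,3S centres (E-allyl plus Z-ketene acetal gives the 2,3-syn pair, trans on the later ring) while creating the methylidene and the Z trisubstituted alkene; the acid is then trapped as its methyl ester.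

Step 10
Reactants: 18 methyl (2R,3S,4Z)-4-{[tert-butyl(diphenyl)silyl]oxymethyl}-5-[(4R)-2,2-dimethyl-1,3-dioxolan-4-yl]-3-ethenyl-2-[(5E)-6-iodohepta-1,5-dien-2-yl]pent-4-enoate
Product: 20 methyl (1R,2S,5E)-2-[(1Z)-3-{[tert-butyl(diphenyl)silyl]oxy}-1-[(4R)-2,2-dimethyl-1,3-dioxolan-4-yl]prop-1-en-2-yl]-5-methyl-9-methylidenecyclonon-5-ene-1-carboxylate, via alkylborane 19 (not isolated)
Conditions: Sia2BH (1.3 equiv), THF, 0 °C; then syringe-pump addition (final 2 mM) to Pd(dppf)Cl2 (20 mol%), AsPh3 (40 mol%), Cs2CO3 (3 equiv), DMF/THF/H2O, 50 °C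
Reagents that add atoms: none
Why: Disiamylborane hydroborates the monosubstituted vinyl group much faster than the hindered 1,1-disubstituted methylidene or the trisubstituted alkenes, and the primary alkylborane closes the nine-membered ring by intramolecular B-alkyl Suzuki–Miyaura coupling with retention of the E vinyl iodide geometry, no stereocentre being touched.

Step 11
Reactants: 20 methyl (1R,2S,5E)-2-[(1Z)-3-{[tert-butyl(diphenyl)silyl]oxy}-1-[(4R)-2,2-dimethyl-1,3-dioxolan-4-yl]prop-1-en-2-yl]-5-methyl-9-methylidenecyclonon-5-ene-1-carboxylate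
Product: 21 methyl (1R,2S,5E)-2-[(2Z)-1-{[tert-butyl(diphenyl)silyl]oxy}-4-oxobut-2-en-2-yl]-5-methyl-9-methylidenecyclonon-5-ene-1-carboxylate
Conditions: H5IO6 (1.5 equiv), EtOAc, 0 °C → rt
Reagents that add atoms: none
Why: Periodic acid hydrolyses the terminal acetonide and cleaves the liberated 1,2-diol (Malaprade cleavage), unmasking the former dioxolane carbon as the enal carbon while the silyl ether and the alkenes survive.

Step 12
Reactants: 21 methyl (1R,2S,5E)-2-[(2Z)-1-{[tert-butyl(diphenyl)silyl]oxy}-4-oxobut-2-en-2-yl]-5-methyl-9-methylidenecyclonon-5-ene-1-carboxylate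
Product: 22 methyl (1R,2S,5E)-2-[(2Z,4E)-1-{[tert-butyl(diphenyl)silyl]oxy}-6-oxohepta-2,4-dien-2-yl]-5-methyl-9-methylidenecyclonon-5-ene-1-carboxylate
Conditions: Ph3P=CHC(O)CH3 (1.5 equiv), CH2Cl2, 40 °C
Reagents that add atoms: 1-(triphenylphosphoranylidene)propan-2-one (CC(=O)C=P(c1ccccc1)(c1ccccc1)c1ccccc1)
Why: Wittig olefination with a stabilised ylide gives the E enone selectively and is too weakly basic to epimerise C1.

Step 13
Reactants: 22 methyl (1R,2S,5E)-2-[(2Z,4E)-1-{[tert-butyl(diphenyl)silyl]oxy}-6-oxohepta-2,4-dien-2-yl]-5-methyl-9-methylidenecyclonon-5-ene-1-carboxylate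
Product: 23 methyl (1R,2S,5E)-2-[(2Z,4E)-1-{[tert-butyl(diphenyl)silyl]oxy}-6-hydroxy-6-methylhepta-2,4-dien-2-yl]-5-methyl-9-methylidenecyclonon-5-ene-1-carboxylate
Conditions: MeMgBr (1.3 equiv), THF, −78 °C; sat. aq. NH4Cl
Reagents that add atoms: methylmagnesium bromide (C[Mg]Br)
Why: Grignard 1,2-addition to the methyl ketone at −78 °C is far faster than attack on the hindered α-branched methyl ester and gives the tertiary allylic alcohol.

Step 14
Reactants: 23 methyl (1R,2S,5E)-2-[(2Z,4E)-1-{[tert-butyl(diphenyl)silyl]oxy}-6-hydroxy-6-methylhepta-2,4-dien-2-yl]-5-methyl-9-methylidenecyclonon-5-ene-1-carboxylate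
Product: 25 methyl (1R,2S,5E)-2-[(2Z,4E)-1-(acetyloxy)-6-hydroxy-6-methylhepta-2,4-dien-2-yl]-5-methyl-9-methylidenecyclonon-5-ene-1-carboxylate, via diol 24 (not isolated)
Conditions: Bu4NF (1.2 equiv), AcOH (1.2 equiv), THF, 0 °C → rt; then pyridine, Ac2O (1.5 equiv), 0 °C
Reagents that add atoms: acetic anhydride (CC(=O)OC(C)=O)
Why: Buffered fluoride cleaves the silyl ether without epimerising C1, and acetic anhydride in pyridine without DMAP acylates only the primary allylic hydroxyl, the tertiary alcohol being unreactive.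

**Compound list**

1 | pent-3-yn-1-ol | CC#CCCO | starting material
2 | [(2E)-5-{[chlorobis(cyclopentadienyl)zirconio]oxy}pent-2-en-2-yl]chlorobis(cyclopentadienyl)zirconium | C/C(=C\CCO[Zr](Cl)(C1C=CC=C1)C1C=CC=C1)[Zr](Cl)(C1C=CC=C1)C1C=CC=C1 | intermediate
3 | (E)-4-iodopent-3-en-1-ol | C/C(I)=C\CCO | intermediate
4 | (E)-4-iodopent-3-en-1-yl 4-methylbenzenesulfonate | C/C(I)=C\CCOS(=O)(=O)c1ccc(C)cc1 | intermediate
5 | (E)-6-iodohept-5-en-1-yne | C/C(I)=C\CCC#C | intermediate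
6 | dimethyl[(1E,5E)-6-iodo-2-methylhepta-1,5-dien-1-yl]alumane | C/C(I)=C\CC/C(C)=C/[Al](C)C | intermediate
7 | methyl (2E,6E)-7-iodo-3-methylocta-2,6-dienoate | COC(=O)/C=C(\C)CC/C=C(\C)I | intermediate
8 | (2E,6E)-7-iodo-3-methylocta-2,6-dienoic acid | OC(=O)/C=C(\C)CC/C=C(\C)I | intermediate
9 | tert-butyl(diphenyl)(prop-2-yn-1-yloxy)silane | C#CCO[Si](c1ccccc1)(c1ccccc1)C(C)(C)C | starting material
10 | tert-butyl(pent-4-en-2-yn-1-yloxy)diphenylsilane | C=CC#CCO[Si](c1ccccc1)(c1ccccc1)C(C)(C)C | intermediate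
11 | (S)-2,2-dimethyl-1,3-dioxolane-4-carbaldehyde (2,3-O-isopropylidene-L-glyceraldehyde) | O=C[C@@H]1COC(C)(C)O1 | starting material
12 | (1R,2E)-2-{[tert-butyl(diphenyl)silyl]oxymethyl}-1-[(4S)-2,2-dimethyl-1,3-dioxolan-4-yl]penta-2,4-dien-1-ol (silyloxymethyl cis to vinyl) | C=C/C=C(\CO[Si](c1ccccc1)(c1ccccc1)C(C)(C)C)[C@@H](O)[C@@H]1COC(C)(C)O1 | intermediate
13 | (2E,6E)-7-iodo-3-methylocta-2,6-dienoyl chloride | ClC(=O)/C=C(\C)CC/C=C(\C)I | intermediate
14 | (1R,2E)-2-{[tert-butyl(diphenyl)silyl]oxymethyl}-1-[(4S)-2,2-dimethyl-1,3-dioxolan-4-yl]penta-2,4-dien-1-yl (2E,6E)-7-iodo-3-methylocta-2,6-dienoate | C=C/C=C(\CO[Si](c1ccccc1)(c1ccccc1)C(C)(C)C)[C@@H](OC(=O)/C=C(\C)CC/C=C(\C)I)[C@@H]1COC(C)(C)O1 | intermediate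
15 | {[(1Z,6E)-1-{[(1R,2E)-2-{[tert-butyl(diphenyl)silyl]oxymethyl}-1-[(4S)-2,2-dimethyl-1,3-dioxolan-4-yl]penta-2,4-dien-1-yl]oxy}-7-iodo-3-methylideneocta-1,6-dien-1-yl]oxy}(trimethyl)silane (Me3SiO cis to C3) | C=C/C=C(\CO[Si](c1ccccc1)(c1ccccc1)C(C)(C)C)[C@@H](O/C(O[Si](C)(C)C)=C/C(=C)CC/C=C(\C)I)[C@@H]1COC(C)(C)O1 | intermediate
16 | trimethylsilyl (2R,3S,4Z)-4-{[tert-butyl(diphenyl)silyl]oxymethyl}-5-[(4R)-2,2-dimethyl-1,3-dioxolan-4-yl]-3-ethenyl-2-[(5E)-6-iodohepta-1,5-dien-2-yl]pent-4-enoate | C=C[C@H](/C(CO[Si](c1ccccc1)(c1ccccc1)C(C)(C)C)=C/[C@@H]1COC(C)(C)O1)[C@H](C(=C)CC/C=C(\C)I)C(=O)O[Si](C)(C)C | intermediate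
17 | (2R,3S,4Z)-4-{[tert-butyl(diphenyl)silyl]oxymethyl}-5-[(4R)-2,2-dimethyl-1,3-dioxolan-4-yl]-3-ethenyl-2-[(5E)-6-iodohepta-1,5-dien-2-yl]pent-4-enoic acid | C=C[C@H](/C(CO[Si](c1ccccc1)(c1ccccc1)C(C)(C)C)=C/[C@@H]1COC(C)(C)O1)[C@H](C(=C)CC/C=C(\C)I)C(=O)O | intermediate
18 | methyl (2R,3S,4Z)-4-{[tert-butyl(diphenyl)silyl]oxymethyl}-5-[(4R)-2,2-dimethyl-1,3-dioxolan-4-yl]-3-ethenyl-2-[(5E)-6-iodohepta-1,5-dien-2-yl]pent-4-enoate | C=C[C@H](/C(CO[Si](c1ccccc1)(c1ccccc1)C(C)(C)C)=C/[C@@H]1COC(C)(C)O1)[C@H](C(=C)CC/C=C(\C)I)C(=O)OC | intermediate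
19 | methyl (2R,3S,4Z)-3-{2-[bis(3-methylbutan-2-yl)boranyl]ethyl}-4-{[tert-butyl(diphenyl)silyl]oxymethyl}-5-[(4R)-2,2-dimethyl-1,3-dioxolan-4-yl]-2-[(5E)-6-iodohepta-1,5-dien-2-yl]pent-4-enoate | CC(C)C(C)B(C(C)C(C)C)CC[C@H](/C(CO[Si](c1ccccc1)(c1ccccc1)C(C)(C)C)=C/[C@@H]1COC(C)(C)O1)[C@H](C(=C)CC/C=C(\C)I)C(=O)OC | intermediate
20 | methyl (1R,2S,5E)-2-[(1Z)-3-{[tert-butyl(diphenyl)silyl]oxy}-1-[(4R)-2,2-dimethyl-1,3-dioxolan-4-yl]prop-1-en-2-yl]-5-methyl-9-methylidenecyclonon-5-ene-1-carboxylate | C=C1CC/C=C(\C)CC[C@H](/C(CO[Si](c2ccccc2)(c2ccccc2)C(C)(C)C)=C/[C@@H]2COC(C)(C)O2)[C@H]1C(=O)OC | intermediate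
21 | methyl (1R,2S,5E)-2-[(2Z)-1-{[tert-butyl(diphenyl)silyl]oxy}-4-oxobut-2-en-2-yl]-5-methyl-9-methylidenecyclonon-5-ene-1-carboxylate | C=C1CC/C=C(\C)CC[C@H](/C(CO[Si](c2ccccc2)(c2ccccc2)C(C)(C)C)=C/C=O)[C@H]1C(=O)OC | intermediate
22 | methyl (1R,2S,5E)-2-[(2Z,4E)-1-{[tert-butyl(diphenyl)silyl]oxy}-6-oxohepta-2,4-dien-2-yl]-5-methyl-9-methylidenecyclonon-5-ene-1-carboxylate | C=C1CC/C=C(\C)CC[C@H](/C(CO[Si](c2ccccc2)(c2ccccc2)C(C)(C)C)=C/C=C/C(C)=O)[C@H]1C(=O)OC | intermediate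
23 | methyl (1R,2S,5E)-2-[(2Z,4E)-1-{[tert-butyl(diphenyl)silyl]oxy}-6-hydroxy-6-methylhepta-2,4-dien-2-yl]-5-methyl-9-methylidenecyclonon-5-ene-1-carboxylate | C=C1CC/C=C(\C)CC[C@H](/C(CO[Si](c2ccccc2)(c2ccccc2)C(C)(C)C)=C/C=C/C(C)(C)O)[C@H]1C(=O)OC | intermediate
24 | methyl (1R,2S,5E)-2-[(2Z,4E)-1,6-dihydroxy-6-methylhepta-2,4-dien-2-yl]-5-methyl-9-methylidenecyclonon-5-ene-1-carboxylate | C=C1CC/C=C(\C)CC[C@H](/C(CO)=C/C=C/C(C)(C)O)[C@H]1C(=O)OC | intermediate
25 | methyl (1R,2S,5E)-2-[(2Z,4E)-1-(acetyloxy)-6-hydroxy-6-methylhepta-2,4-dien-2-yl]-5-methyl-9-methylidenecyclonon-5-ene-1-carboxylate | C=C1CC/C=C(\C)CC[C@H](/C(=C/C=C/C(C)(C)O)COC(C)=O)[C@H]1C(=O)OC | target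

**Step count and risks**

Total: 14 steps (telescoped operations counted once). Longest linear sequence: 12 steps (1 → 3 → 4 → 5 → 7 → 8 → 14 → 18 → 20 → 21 → 22 → 23 → 25).

Most likely to fail, first: step 10. The hydroboration must discriminate the vinyl group from the methylidene, and the strained (E)-cyclononene must close in competition with oligomerisation. The fallback sets out from 18 and drops boron altogether. Cp2Zr(H)Cl (1.2 equiv, CH2Cl2, rt), which adds to monosubstituted alkenes far faster than to 1,1-disubstituted ones, gives the primary alkylzirconocene F1. This is added slowly to Pd(PPh3)4 (10 mol%) and ZnCl2 (1 equiv) in THF at 45 °C, where zirconium-to-zinc transmetalation and an intramolecular Negishi coupling with the vinyl iodide close the ring. The fallback rejoins the route at 20.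

Second: step 9. The risks are the site of γ-deprotonation, the ketene acetal geometry (which decides the C1 configuration), and chair versus boat. The fallback sets out from 8 and changes the enolisation mode. The dianion of 8 (2.2 equiv LiN(iPr)2, THF, −78 °C) is protonated kinetically at the α-carbon (AcOH quench) to give (6E)-7-iodo-3-methylideneoct-6-enoic acid F2. This is esterified with 12 (N,N'-diisopropylcarbodiimide, cat. DMAP, CH2Cl2, 0 °C) to the β,γ-unsaturated ester F3. Ordinary α-deprotonation of F3 with KN(SiMe3)2 and Me3SiCl in THF–DMPU at −78 °C, conditions that place Me3SiO cis to the α-substituent, gives the same silyl ketene acetal, so the fallback rejoins the route at 15.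

Third: step 7. The risks are regiocontrol in the catalytic coupling and the anti:syn ratio with the acetonide aldehyde. The fallback sets out from 11 and uses a stoichiometric vinylalane aldol. Methyl propiolate and vinyl bromide (Pd(PPh3)2Cl2, CuI, K2CO3, THF) give methyl pent-4-en-2-ynoate F4. cis-Hydroalumination with iBu2AlH/N-methylmorpholine N-oxide (THF, 0 °C), then addition of 11 at −78 °C, gives methyl (2Z)-2-[(R)-[(4S)-2,2-dimethyl-1,3-dioxolan-4-yl](hydroxy)methyl]penta-2,4-dienoate F5, with the ester cis to the vinyl group and Felkin–Anh control at the carbinol. iBu2AlH (3 equiv, CH2Cl2, −78 °C) reduces the ester to (1R,2E)-1-[(4S)-2,2-dimethyl-1,3-dioxolan-4-yl]-2-(hydroxymethyl)penta-2,4-dien-1-ol F6. Selective silylation of the primary hydroxyl (tBuPh2SiCl, imidazole, CH2Cl2, 0 °C) rejoins the route at 12.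

**Further compounds**

F1 | step 10 | chlorobis(cyclopentadienyl){2-[(3S,4R)-substituted]ethyl}zirconium: the primary alkylzirconocene from hydrozirconation of the vinyl group of 18 | Cl[Zr](CC[C@H](/C(CO[Si](c1ccccc1)(c1ccccc1)C(C)(C)C)=C/[C@@H]1COC(C)(C)O1)[C@H](C(=C)CC/C=C(\C)I)C(=O)OC)(C1C=CC=C1)C1C=CC=C1
F2 | step 9 | (6E)-7-iodo-3-methylideneoct-6-enoic acid | OC(=O)CC(=C)CC/C=C(\C)I
F3 | step 9 | (1R,2E)-2-{[tert-butyl(diphenyl)silyl]oxymethyl}-1-[(4S)-2,2-dimethyl-1,3-dioxolan-4-yl]penta-2,4-dien-1-yl (6E)-7-iodo-3-methylideneoct-6-enoate | C=C/C=C(\CO[Si](c1ccccc1)(c1ccccc1)C(C)(C)C)[C@@H](OC(=O)CC(=C)CC/C=C(\C)I)[C@@H]1COC(C)(C)O1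
F4 | step 7 | methyl pent-4-en-2-ynoate | C=CC#CC(=O)OC
F5 | step 7 | methyl (2Z)-2-[(R)-[(4S)-2,2-dimethyl-1,3-dioxolan-4-yl](hydroxy)methyl]penta-2,4-dienoate | C=C/C=C(\C(=O)OC)[C@@H](O)[C@@H]1COC(C)(C)O1
F6 | step 7 | (1R,2E)-1-[(4S)-2,2-dimethyl-1,3-dioxolan-4-yl]-2-(hydroxymethyl)penta-2,4-dien-1-ol | C=C/C=C(\CO)[C@@H](O)[C@@H]1COC(C)(C)O1
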